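(The earlier runs and the new flask come from a simulation for substances that don't exist, noise included.)

Cut X to 25.0 mM in the noon run, keep G at 80.0 mM, and decide from the two runs so far whether that charge is worth making.

common to all: G 80.0 mM

| run | X | time |
|---|---|---|
| spring | 160 mM |  |
| summer | 80.0 mM |  |
| noon | 25.0 mM | 34 min |

| run | time / min | [J] / mM |
|---|---|---|
| spring run | 4.2 | 20.4 |
| spring run | 8.5 | 34.6 |
| spring run | 13 | 42.9 |
| spring run | 17 | 46.6 |
| spring run | 21 | 49.8 |
| spring run | 26 | 51.8 |
| spring run | 30 | 53.1 |
| spring run | 34 | 54.6 |
| summer run | 4.2 | 15.0 |
| summer run | 8.5 | 27.8 |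
| summer run | 13 | 36.8 |
| summer run | 17 | 39.8 |
| summer run | 21 | 39.8 |
| summer run | 26 | 40.7 |
| summer run | 30 | 42.5 |
| summer run | 34 | 43.9 |

(standard deviation of a reading: 1 mM)

- Overall: G + X -> J.
- Constant volume, constant temperature.
- "The second partner" is X.
- An order is taken over about fifteen percent of the charge, up and down.

- the exponent of [X] in the starting rate at the charge of the spring run (at the point where two percent of the G have become J)
- J in the noon run at 34 min, as a share of the G charged
- which of these the readings show (the second partner is lost in pairs / the product speeds the reaction / the product binds the substrate)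

The decision hangs on how much X goes astray. One J takes one X, so X is the limiting reagent of the noon run, and J there can reach 31.2% of the G charged. At 34 min the spring run reads 54.6 mM of J from 160 mM of X, and the summer run reads 43.9 mM from 80.0 mM, so twice the X gave 1.24 times the J.

The measure used here is the waste coefficient w: the X charged that is not J at 34 min, per J made, per mM of X charged. It reads 0.0103 mM⁻¹ in the summer run and 0.0121 mM⁻¹ in the spring run. These two readings lie close, as they should if the waste grows with the square of [X] while the J route grows with [X].

This reckoning is my own. It takes the summer value, from the charge nearer to that of the noon run, and sets J equal to the X charge divided by one plus w times that charge. The noon run then gives 19.9 mM of J, or 24.9% of the G charged. That estimate puts 79.6% of the X into J, against a reading of 54.9% in the summer run, so the noon charge stands.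

The forecast differs from this reckoning. It gives an order in X of 0.6 (0.35 to 1) and J at 12% (6% to 27%), and it chooses "the product binds the substrate": “Sequestration of G by J fits better”.

The flask gives an order of 0.39, J at 25.0%, and "the second partner is lost in pairs".

    G ⇌ L + Q (0.1698 min⁻¹, 0.3876 M⁻¹ min⁻¹)
    L + X → J (4.392 M⁻¹ min⁻¹)
    2 X → Wa (1.098 M⁻¹ min⁻¹)

In the noon run J stands at 20.0 mM from 25.0 mM of X, which gives a w of 0.01000 mM⁻¹, beside the 0.0103 mM⁻¹ carried from the summer run. The loss of X by pairs to Wa is the reason for that waste: the noon run without this step reaches 31.2% of the G charged, 6.2 percentage points higher. In that run without the step, J at 34 min is 25.0 mM from the 25.0 mM of X charged.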